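The C11–C12 link between the two bicycles is opened to a sulfone and an aldehyde, and both halves are traced to one trans-fused enedione whose ring B is (R)-carvone. The key step closes ring A by forming C3–C4: hydrogen-atom transfer from an iron hydride turns the isopropenyl group into the tertiary C4 radical, which adds to the carbon of a pendant nitrile and leaves the C3 ketone. It exploits the gem-dimethyl quaternary C4 next to oxygenated C3 in ring A, a motif present in both bicycles. The precursor is (R)-carvone that carries a methyl and a 2-cyanoethyl group on the future C10, the cyanoethyl arm trans to the isopropenyl group.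

Key step: step 3

Remark: terpenoid locants are used (ring A = C1–C5 and C10, ring B = C5–C10, C11 on C9, C12 on C9′, primed locants for the right bicycle), and β is the face of the C10 methyl group.

**Step 1**
Reactants: 1 (R)-carvone; 2 iodomethane
Product: 4 6-methylcarvone (C6 epimer mixture; methyl trans to isopropenyl expected as the major epimer), via lithium dienolate 3 (not isolated)
Conditions: LiN(iPr)2 (LDA), THF, −78 °C; MeI, −78 → 0 °C
Reagents that add atoms: iodomethane, CI
Why: Kinetic α′-deprotonation of the enone and enolate C-methylation (enolate alkylation); the new C6 centre may form as an epimer mixture because step 2 makes this carbon planar again.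

**Step 2**
Reactants: 4 6-methylcarvone; 5 acrylonitrile
Product: 7 6-(2-cyanoethyl)-6-methylcarvone (cyanoethyl trans to isopropenyl), via lithium enolate 6 (not isolated)
Conditions: LiN(iPr)2 (LDA), THF, −78 °C; acrylonitrile (1.1 equiv, slow addition), −78 °C; AcOH, −78 °C
Reagents that add atoms: acrylonitrile, C=CC#N
Why: Michael addition (cyanoethylation) of the tetrasubstituted lithium enolate; the acceptor approaches the enolate face opposite the adjacent isopropenyl group, which sets the quaternary centre (future C10) with the cyanoethyl arm trans to isopropenyl, and the cold acetic acid quench protonates the nitrile anion before it can add to more acrylonitrile or across the ring to the enone.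

**Step 3**
Reactants: 7 6-(2-cyanoethyl)-6-methylcarvone
Product: 9 trans-fused enedione (4,4,8,10-tetramethyl-trans-decal-7-ene-3,9-dione), via N–H ketimine 8 (not isolated)
Conditions: Fe(acac)3 (30 mol %), PhSiH3 (2.5 equiv), EtOH, 60 °C; then 1 M HCl, THF, rt
Reagents that add atoms: water, O
Why: Fe(acac)3 and PhSiH3 form an iron hydride that transfers a hydrogen atom to the CH2 terminus of the isopropenyl group (Markovnikov), the tertiary C4 radical adds to the nitrile carbon, and the iminyl radical is reduced by divalent iron and protonated by ethanol to ketimine 8, which returns the iron to the cycle and is hydrolysed to the C3 ketone on acid work-up. The closest known reaction type is the iron-hydride hydrogen-atom-transfer cyclisation of unactivated alkenes onto nitriles to give cyclic ketones. Ring A is closed in the 6-exo-dig mode through a chair in which the C5–C4 and C10–C1 bonds are both equatorial on ring B. No stereocentre is formed: C4 becomes the gem-dimethyl carbon and the trans ring fusion (5α-H, 10β-CH3) is already fixed by carvone C5 and by the anti alkylation of step 2. The step needs hydrogen-atom transfer to the electron-rich 1,1-disubstituted alkene and none to the electron-poor trisubstituted enone, which the polarity difference of the two alkenes should secure. The C4 radical has no competing acceptor within reach, since attack on C7 or C8 would require a four-membered or a 5-endo closure.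

**Step 4**
Reactants: 9 trans-fused enedione
Product: 10 3β-hydroxy-4,4,8,10-tetramethyl-trans-decal-7-en-9-one
Conditions: NaBH4 (0.5 equiv), MeOH/CH2Cl2 (1:1), −78 → −40 °C
Reagents that add atoms: none
Why: Chemoselective borohydride reduction: the saturated C3 ketone should react well before the conjugated C9 ketone (flanked by quaternary C10 and the C8 methyl), and axial hydride delivery from the α face, away from the axial 4β-methyl, gives the equatorial 3β-alcohol.

**Step 5**
Reactants: 10 3β-hydroxy enone; 11 tert-butyldimethylsilyl triflate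
Product: 12 3β-TBS ether of 10
Conditions: TBSOTf, 2,6-lutidine, CH2Cl2, −78 → 0 °C
Reagents that add atoms: tert-butyldimethylsilyl trifluoromethanesulfonate, CC(C)(C)[Si](C)(C)OS(=O)(=O)C(F)(F)F
Why: Silyl ether formation with the silyl triflate, which is reactive enough for the hindered C3 hydroxyl next to the gem-dimethyl group; the C9 ketone has no α′ hydrogen and should not be enolised by 2,6-lutidine.

**Step 6**
Reactants: 12 TBS-protected enone; 13 methyltriphenylphosphonium bromide
Product: 14 C7=C8/C9=C11 diene (9-methylene compound)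
Conditions: Ph3PCH3Br, KOtBu, THF, 0 °C → reflux
Reagents that add atoms: methyltriphenylphosphonium bromide, C[P+](c1ccccc1)(c1ccccc1)c1ccccc1.[Br-]
Why: Wittig methylenation: the small unstabilised ylide converts the hindered C9 ketone into the exocyclic C9=C11 alkene of a fixed transoid diene; no stereocentre is made.

**Step 7**
Reactants: 14 diene
Product: 16 3β-TBSO-drim-7-en-11-ol (9β-hydroxymethyl; 9α-H), via B-alkyl-9-BBN 15 (not isolated)
Conditions: 9-BBN (1.5 equiv), THF, 0 → 60 °C; then NaOH aq., 30% H2O2, 0 °C → rt
Reagents that add atoms: hydrogen peroxide, OO; 9-borabicyclo[3.3.1]nonane, B1C2CCCC1CCC2 (its boron stays only in 15)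
Why: Hydroboration–oxidation: 9-BBN should add only to the terminal 1,1-disubstituted alkene with boron on C11, and hydrogen is delivered to C9 from the α face because the axial C10 methyl blocks the β face, which sets 9α-H (C11 equatorial, β) and leaves C7=C8 untouched.

**Step 8**
Reactants: 16 left-half alcohol (first portion); 17 1-phenyl-1H-tetrazole-5-thiol
Product: 18 C11 1-phenyl-1H-tetrazol-5-yl sulfide
Conditions: PPh3, DIAD, THF, 0 °C → rt
Reagents that add atoms: 1-phenyl-1H-tetrazole-5-thiol, Sc1nnnn1-c1ccccc1
Why: Mitsunobu thioetherification of the primary C11 alcohol (SN2 at C11; no stereocentre affected).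

**Step 9**
Reactants: 18 sulfide
Product: 19 C11 1-phenyl-1H-tetrazol-5-yl sulfone
Conditions: (NH4)6Mo7O24·4H2O (10 mol %), 30% H2O2, EtOH, 0 °C → rt
Reagents that add atoms: hydrogen peroxide, OO
Why: Molybdate-catalysed peroxide oxidation of sulfide to sulfone, which should be much faster than epoxidation of the hindered trisubstituted C7=C8 alkene.

**Step 10**
Reactants: 16 left-half alcohol (second portion)
Product: 20 right-half alcohol (3′β-TBSO-drimane-11-ol with 8′α-methyl and 8′β-H)
Conditions: [Ir(cod)(PCy3)(py)]PF6 (5 mol %), H2 (1 atm), CH2Cl2, rt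
Reagents that add atoms: none
Why: Hydroxyl-directed hydrogenation with Crabtree's catalyst: the C11 hydroxyl on the β face binds the cationic iridium and both hydrogens are added to C7=C8 from that face, which sets 8′β-H and the equatorial 8′α-methyl (primed locants from here on).

**Step 11**
Reactants: 20 right-half alcohol
Product: 21 right-half aldehyde (9′β-formyl)
Conditions: Dess–Martin periodinane, CH2Cl2, 0 °C → rt
Reagents that add atoms: none
Why: Dess–Martin oxidation of the primary alcohol to the aldehyde under non-basic conditions; the adjacent C9′ centre already has the more stable equatorial configuration.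

**Step 12**
Reactants: 19 left-half sulfone; 21 right-half aldehyde
Product: 23 C11=C12 alkene (3,3′-bis-TBS ether; E isomer expected as the major one), via potassium sulfonyl carbanion 22 (not isolated)
Conditions: KN(SiMe3)2 (KHMDS), DME, −60 °C; then 21, −60 °C → rt; H2O
Reagents that add atoms: none
Why: Julia–Kocienski olefination: the metalated sulfone adds to the aldehyde and the adduct collapses by Smiles rearrangement with loss of SO2 and the tetrazololate to give the C11=C12 alkene; its geometry is irrelevant because step 13 saturates it, and at −60 °C neither C9 nor C9′ should be deprotonated.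

**Step 13**
Reactants: 23 C11=C12 alkene
Product: 24 3,3′-bis-TBS ether of the target
Conditions: 2-nitrobenzenesulfonyl hydrazide (excess, in portions), Et3N, CH2Cl2, rt
Reagents that add atoms: none
Why: Diimide reduction: concerted syn transfer of two hydrogens to the 1,2-disubstituted C11=C12 alkene, which should be reduced far faster than the hindered trisubstituted C7=C8 ring alkene; no metal hydride is present that could move that double bond.

**Step 14**
Reactants: 24 bis-TBS ether
Product: 25 target diol CNP0194061.1
Conditions: HF·pyridine, THF/pyridine, 0 °C → rt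
Reagents that add atoms: none
Why: Fluoride-mediated cleavage of both silyl ethers (desilylation) under buffered conditions that should leave C7=C8 and all stereocentres untouched.

**Compound list**

1 | (R)-carvone, (5R)-2-methyl-5-(prop-1-en-2-yl)cyclohex-2-en-1-one | CC1=CC[C@H](CC1=O)C(C)=C | starting material
2 | iodomethane | CI | starting material
3 | lithium dienolate of 1 (cross-conjugated, O–C1=C6; C5 unchanged) | CC1=CC[C@@H](C(C)=C)C=C1[O-].[Li+] | intermediate
4 | 6-methylcarvone, (5R)-2,6-dimethyl-5-(prop-1-en-2-yl)cyclohex-2-en-1-one, both C6 epimers | CC1=CC[C@@H](C(C)=C)C(C)C1=O | intermediate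
5 | acrylonitrile | C=CC#N | starting material
6 | lithium enolate of 4 (tetrasubstituted, O–C1=C6) | CC1=CC[C@@H](C(C)=C)C(C)=C1[O-].[Li+] | intermediate
7 | 3-[(1S,6S)-1,3-dimethyl-2-oxo-6-(prop-1-en-2-yl)cyclohex-3-en-1-yl]propanenitrile (6-(2-cyanoethyl)-6-methylcarvone; cyanoethyl trans, methyl cis to isopropenyl) | CC1=CC[C@@H](C(C)=C)[C@](C)(CCC#N)C1=O | intermediate
8 | N–H ketimine of 9 at C3 (3-imino-4,4,8,10-tetramethyl-trans-decal-7-en-9-one; 5α-H, 10β-CH3) | CC1=CC[C@H]2C(C)(C)C(=N)CC[C@]2(C)C1=O | intermediate
9 | 4,4,8,10-tetramethyl-trans-decal-7-ene-3,9-dione (5α-H, 10β-CH3) | CC1=CC[C@H]2C(C)(C)C(=O)CC[C@]2(C)C1=O | intermediate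
10 | 3β-hydroxy-4,4,8,10-tetramethyl-trans-decal-7-en-9-one (5α-H, 10β-CH3) | CC1=CC[C@H]2C(C)(C)[C@@H](O)CC[C@]2(C)C1=O | intermediate
11 | tert-butyldimethylsilyl trifluoromethanesulfonate | CC(C)(C)[Si](C)(C)OS(=O)(=O)C(F)(F)F | starting material
12 | 3β-(tert-butyldimethylsilyloxy)-4,4,8,10-tetramethyl-trans-decal-7-en-9-one | CC1=CC[C@H]2C(C)(C)[C@@H](O[Si](C)(C)C(C)(C)C)CC[C@]2(C)C1=O | intermediate
13 | methyltriphenylphosphonium bromide | C[P+](c1ccccc1)(c1ccccc1)c1ccccc1.[Br-] | starting material
14 | 3β-TBSO-4,4,8,10-tetramethyl-9-methylene-trans-decal-7-ene (C7=C8 and C9=C11 diene) | CC1=CC[C@H]2C(C)(C)[C@@H](O[Si](C)(C)C(C)(C)C)CC[C@]2(C)C1=C | intermediate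
15 | B-alkyl-9-BBN from 14 (boron on C11; 9α-H) | CC1=CC[C@H]2C(C)(C)[C@@H](O[Si](C)(C)C(C)(C)C)CC[C@]2(C)[C@H]1CB1C2CCCC1CCC2 | intermediate
16 | 3β-TBSO-drim-7-en-11-ol (9β-CH2OH, 9α-H, 5α-H, 10β-CH3) | CC1=CC[C@H]2C(C)(C)[C@@H](O[Si](C)(C)C(C)(C)C)CC[C@]2(C)[C@H]1CO | intermediate
17 | 1-phenyl-1H-tetrazole-5-thiol | Sc1nnnn1-c1ccccc1 | starting material
18 | C11 (1-phenyl-1H-tetrazol-5-yl) sulfide of 16 | CC1=CC[C@H]2C(C)(C)[C@@H](O[Si](C)(C)C(C)(C)C)CC[C@]2(C)[C@H]1CSc1nnnn1-c1ccccc1 | intermediate
19 | C11 (1-phenyl-1H-tetrazol-5-yl) sulfone | CC1=CC[C@H]2C(C)(C)[C@@H](O[Si](C)(C)C(C)(C)C)CC[C@]2(C)[C@H]1CS(=O)(=O)c1nnnn1-c1ccccc1 | intermediate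
20 | 3′β-TBSO-drimane-11-ol with 8′α-CH3 (8′β-H), 9′β-CH2OH (9′α-H), 5′α-H, 10′β-CH3 | OC[C@H]1[C@H](C)CC[C@H]2C(C)(C)[C@@H](O[Si](C)(C)C(C)(C)C)CC[C@]12C | intermediate
21 | the corresponding 9′β-carbaldehyde (future C12 is the formyl carbon) | O=C[C@H]1[C@H](C)CC[C@H]2C(C)(C)[C@@H](O[Si](C)(C)C(C)(C)C)CC[C@]12C | intermediate
22 | potassium α-sulfonyl carbanion of 19 (at C11) | CC1=CC[C@H]2C(C)(C)[C@@H](O[Si](C)(C)C(C)(C)C)CC[C@]2(C)[C@H]1[CH-]S(=O)(=O)c1nnnn1-c1ccccc1.[K+] | intermediate
23 | 11,12-didehydro derivative of 24 (C11=C12 alkene, E isomer drawn; a Z isomer converges in step 13) | CC1=CC[C@H]2C(C)(C)[C@@H](O[Si](C)(C)C(C)(C)C)CC[C@]2(C)[C@H]1/C=C/[C@H]1[C@H](C)CC[C@H]2C(C)(C)[C@@H](O[Si](C)(C)C(C)(C)C)CC[C@]12C | intermediate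
24 | 3,3′-bis(tert-butyldimethylsilyl) ether of the target | CC1=CC[C@H]2C(C)(C)[C@@H](O[Si](C)(C)C(C)(C)C)CC[C@]2(C)[C@H]1CC[C@H]1[C@H](C)CC[C@H]2C(C)(C)[C@@H](O[Si](C)(C)C(C)(C)C)CC[C@]12C | intermediate
25 | CNP0194061.1: 3β,3′β-diol with C7=C8, 5α/5′α-H, 9α/9′α-H, 10β/10′β-CH3, 8′α-CH3 (8′β-H), C9 and C9′ joined by C11H2–C12H2 | CC1=CC[C@H]2C(C)(C)[C@@H](O)CC[C@]2(C)[C@H]1CC[C@H]1[C@H](C)CC[C@H]2C(C)(C)[C@@H](O)CC[C@]12C | target

**Count**

Total steps: 14. Longest linear sequence: 12 (steps 1–7, then 8–9 or 10–11, then 12–14).

**Steps most likely to fail**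

1. Step 3. The slow 6-exo addition of the C4 radical to the nitrile may be outrun by its reduction, which would give net hydrogenation of the isopropenyl group. The fallback sets out from 7 and comes back at 9. Markovnikov addition of HBr (33% in AcOH, 0 °C) to the isopropenyl group should give the tertiary bromide F1. Slow addition of (Me3Si)3SiH and AIBN in toluene at 90 °C then generates the same C4 radical in a chain process with the hydrogen donor kept dilute (silane-mediated radical cyclisation of a halo nitrile). The iminyl radical takes hydrogen from the silane to give ketimine 8, and 1 M HCl work-up hydrolyses it to 9.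

2. Step 2. The nitrile anion formed in the Michael addition may start oligomerisation of acrylonitrile or add intramolecularly to C7 of the enone (a double Michael closure to a bicyclo[2.2.2]octanone). The fallback sets out from 4 and comes back at 7. Enolate 6 (LDA, THF, −78 °C) is alkylated with allyl bromide, again anti to the isopropenyl group, to give the allyl ketone F2. Disiamylborane (THF, 0 °C) should hydroborate only the monosubstituted alkene to the trialkylborane F3, which trimethylamine N-oxide dihydrate (THF, reflux) oxidises, without touching the enone, to the primary alcohol F4. TEMPO (cat.), PhI(OAc)2 and NH4OAc in MeCN/H2O then convert the alcohol, through the aldehyde and its imine, into nitrile 7.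

3. Step 10. The directed hydrogen delivery has to occur on the face that carries the axial C10 methyl, so turnover may be slow and facial selectivity may be lost. The fallback sets out from 12 and comes back at 20. Hydrogenation (H2, Pd/C, EtOAc) followed by NaOMe in MeOH should give the saturated 8α-methyl ketone F5; this is set under thermodynamic control, because the 8β-methyl epimer suffers a 1,3-diaxial clash with the C10 methyl. Wittig methylenation (Ph3PCH3Br, KOtBu, THF, reflux) gives the exocyclic alkene F6. 9-BBN then adds from the α face to give the B-alkyl-9-BBN F7, which NaOH/H2O2 oxidises to alcohol 20.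

**Further compounds**

F1 | step 3 | Markovnikov HBr adduct of 7 (2-bromopropan-2-yl in place of isopropenyl) | CC1=CC[C@@H](C(C)(C)Br)[C@](C)(CCC#N)C1=O
F2 | step 2 | 6-allyl-6-methylcarvone (allyl trans to isopropenyl) | CC1=CC[C@@H](C(C)=C)[C@](C)(CC=C)C1=O
F3 | step 2 | bis(3-methylbutan-2-yl)borane adduct of F2 at the allyl terminus | CC1=CC[C@@H](C(C)=C)[C@](C)(CCCB(C(C)C(C)C)C(C)C(C)C)C1=O
F4 | step 2 | 6-(3-hydroxypropyl)-6-methylcarvone (hydroxypropyl trans to isopropenyl) | CC1=CC[C@@H](C(C)=C)[C@](C)(CCCO)C1=O
F5 | step 10 | 3β-TBSO-4,4,8α,10-tetramethyl-trans-decal-9-one (8β-H) | O=C1[C@H](C)CC[C@H]2C(C)(C)[C@@H](O[Si](C)(C)C(C)(C)C)CC[C@]12C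
F6 | step 10 | 3β-TBSO-4,4,8α,10-tetramethyl-9-methylene-trans-decalin | C=C1[C@H](C)CC[C@H]2C(C)(C)[C@@H](O[Si](C)(C)C(C)(C)C)CC[C@]12C
F7 | step 10 | B-alkyl-9-BBN from F6 (boron on C11; 9α-H) | C1CCC2CCCC1B2C[C@H]1[C@H](C)CC[C@H]2C(C)(C)[C@@H](O[Si](C)(C)C(C)(C)C)CC[C@]12C
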